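Assumption: the target SMILES has no stereocentre and no configurational descriptor on the biaryl axis, so there is no stereochemical element to set and the compound is made as drawn.

## Retrosynthetic overview

1. Target 14 comes from protected biflavone 13 by one BCl3 treatment that removes three benzyl ethers and the chelated 5-OMe.
2. The pyranone ring of the C-methylated flavone unit is formed last, by crossed Claisen condensation of biaryl ester 6 with acetophenone 11 and cyclodehydration through the only free phenol, which fixes the 6-methyl regiochemistry.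
3. Key disconnection: the C3'–C8'' biaryl bond joins two innately nucleophilic carbons (a phenol ortho carbon and a phloroglucinol-type CH). The phenol ortho carbon is polarity-reversed as the α-oxo carbenoid from o-quinone diazide 4 (an enolonium equivalent), which attacks C8–H of tri-O-benzylapigenin 2.
4. 4 comes from methyl 3-amino-4-hydroxybenzoate, 2 from apigenin, and 11 from 2,6-dimethoxytoluene by C–H borylation/oxidation and ortho-acylation.
5. Ring order: the apigenin unit is bought intact, then the biaryl bond is made, then the second pyranone ring.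

## Route

Step 1
Reactants: 1 apigenin
Product: 2 5,7-bis(benzyloxy)-2-[4-(benzyloxy)phenyl]-4H-chromen-4-one
Conditions: BnBr (4 equiv), K2CO3 (6 equiv), DMF, 80 °C, 16 h
Reagents that add atoms: benzyl bromide, BrCc1ccccc1
Why: Williamson ether synthesis, in which heating in DMF with excess base also alkylates the hydrogen-bonded 5-OH so that no free OH is left for the carbenoid step.

Step 2
Reactants: 3 methyl 3-amino-4-hydroxybenzoate
Product: 4 methyl 3-diazo-4-oxocyclohexa-1,5-diene-1-carboxylate (o-quinone diazide, used as a titrated solution kept in the dark)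
Conditions: t-BuONO (1.2 equiv), AcOH (cat.), MeCN, 0 °C, dark
Reagents that add atoms: tert-butyl nitrite, CC(C)(C)ON=O
Why: Aprotic diazotisation of an o-aminophenol, whose diazonium ion loses the phenol proton to give the diazo ketone, stabilised by the para ester.

Step 3
Reactants: 2 5,7-bis(benzyloxy)-2-[4-(benzyloxy)phenyl]-4H-chromen-4-one; 4 methyl 3-diazo-4-oxocyclohexa-1,5-diene-1-carboxylate
Product: 6 methyl 3-{5,7-bis(benzyloxy)-2-[4-(benzyloxy)phenyl]-4-oxo-4H-chromen-8-yl}-4-methoxybenzoate, via phenol 5 (not isolated)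
Conditions: Rh2(esp)2 (2 mol%, esp = α,α,α',α'-tetramethyl-1,3-benzenedipropanoate), PhCF3, 60 °C, 4 (1.5 equiv) added over 4 h; evaporate; then MeI, K2CO3, DMF, 40 °C
Reagents that add atoms: iodomethane, CI
Why: Proposed new method: loss of N2 from 4 at the dirhodium catalyst gives a quinoid α-oxo carbenoid (an enolonium equivalent) whose electrophilic carbon, the future C3', is attacked by C8 of 2, the most electron-rich and least hindered arene CH and the site where 5,7-dialkoxyflavones take up electrophiles, then proton transfer and tautomerisation give phenol 5, which Williamson methylation converts into 6; the closest known reaction type is dirhodium-catalysed aromatic C–H substitution of electron-rich arenes by cyclic α-diazo ketones (2-diazo-1,3-diones, diazonaphthoquinones).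

Step 4
Reactants: 7 2,6-dimethoxytoluene
Product: 9 3,5-dimethoxy-4-methylphenol, via arylboronate 8 (not isolated)
Conditions: [Ir(OMe)(cod)]2 (1 mol%), 4,4'-di-tert-butyl-2,2'-bipyridine (2 mol%), B2pin2 (0.6 equiv), THF, 80 °C; then KHSO5 (as Oxone), acetone/H2O, rt
Reagents that add atoms: bis(pinacolato)diboron, CC1(C)OB(OC1(C)C)B1OC(C)(C)C(C)(C)O1 (boron carried only in 8); potassium peroxymonosulfate, [K+].OOS(=O)(=O)[O-]
Why: Sterically controlled iridium-catalysed C–H borylation takes the only CH without an ortho substituent (para to the methyl), and ipso-oxidation of the C–B bond gives the phenol in one pot.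

Step 5
Reactants: 9 3,5-dimethoxy-4-methylphenol
Product: 11 1-(6-hydroxy-2,4-dimethoxy-3-methylphenyl)ethan-1-one, via aryl acetate 10 (not isolated)
Conditions: AcCl (1.2 equiv), Sc(OTf)3 (10 mol%), toluene/MeNO2, 100 °C
Reagents that add atoms: acetyl chloride, CC(Cl)=O
Why: Lewis-acid-catalysed O-acylation and Fries rearrangement (ortho-acylation of a phenol) can give only one regioisomer because the two free positions are equivalent and both ortho to OH.

Step 6
Reactants: 6 methyl 3-{5,7-bis(benzyloxy)-2-[4-(benzyloxy)phenyl]-4-oxo-4H-chromen-8-yl}-4-methoxybenzoate; 11 1-(6-hydroxy-2,4-dimethoxy-3-methylphenyl)ethan-1-one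
Product: 13 5,7-bis(benzyloxy)-2-[4-(benzyloxy)phenyl]-8-[5-(5,7-dimethoxy-6-methyl-4-oxo-4H-chromen-2-yl)-2-methoxyphenyl]-4H-chromen-4-one, via diketone 12 (not isolated)
Conditions: 11 (2 equiv), LiN(SiMe3)2 (4.2 equiv), THF, −78 °C; add 6, −78 °C → rt; AcOH quench, evaporate; then p-TsOH·H2O (20 mol%), toluene, 90 °C
Reagents that add atoms: none
Why: The lithium dianion of 11 undergoes crossed Claisen condensation with the non-enolisable ester 6 to give 1,3-diketone 12, and acid-catalysed cyclodehydration (the closing stage of a Baker–Venkataraman-type flavone synthesis) can use only the single free phenol, which places the methyl group at C6.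

Step 7
Reactants: 13 5,7-bis(benzyloxy)-2-[4-(benzyloxy)phenyl]-8-[5-(5,7-dimethoxy-6-methyl-4-oxo-4H-chromen-2-yl)-2-methoxyphenyl]-4H-chromen-4-one
Product: 14 Taiwanhomoflavone A
Conditions: BCl3 (10 equiv), pentamethylbenzene (6 equiv), CH2Cl2, −78 °C → rt; MeOH quench, aqueous work-up
Reagents that add atoms: none
Why: Chelation-controlled Lewis-acid ether cleavage, in which BCl3 with a benzyl-cation scavenger removes the three benzyl ethers and, through a six-membered boron chelate with the C4 carbonyl, only the peri 5-OMe, while the non-chelated 7-OMe and 4'-OMe remain.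

## Compound list

1 | apigenin, 5,7-dihydroxy-2-(4-hydroxyphenyl)-4H-chromen-4-one | O=c1cc(-c2ccc(O)cc2)oc2cc(O)cc(O)c12 | starting material
2 | 5,7-bis(benzyloxy)-2-[4-(benzyloxy)phenyl]-4H-chromen-4-one | O=c1cc(-c2ccc(OCc3ccccc3)cc2)oc2cc(OCc3ccccc3)cc(OCc3ccccc3)c12 | intermediate
3 | methyl 3-amino-4-hydroxybenzoate | COC(=O)c1ccc(O)c(N)c1 | starting material
4 | methyl 3-diazo-4-oxocyclohexa-1,5-diene-1-carboxylate | COC(=O)C1=CC(=[N+]=[N-])C(=O)C=C1 | intermediate
5 | methyl 3-{5,7-bis(benzyloxy)-2-[4-(benzyloxy)phenyl]-4-oxo-4H-chromen-8-yl}-4-hydroxybenzoate | COC(=O)c1ccc(O)c(-c2c(OCc3ccccc3)cc(OCc3ccccc3)c3c(=O)cc(-c4ccc(OCc5ccccc5)cc4)oc23)c1 | intermediate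
6 | methyl 3-{5,7-bis(benzyloxy)-2-[4-(benzyloxy)phenyl]-4-oxo-4H-chromen-8-yl}-4-methoxybenzoate | COC(=O)c1ccc(OC)c(-c2c(OCc3ccccc3)cc(OCc3ccccc3)c3c(=O)cc(-c4ccc(OCc5ccccc5)cc4)oc23)c1 | intermediate
7 | 2,6-dimethoxytoluene | COc1cccc(OC)c1C | starting material
8 | 2-(3,5-dimethoxy-4-methylphenyl)-4,4,5,5-tetramethyl-1,3,2-dioxaborolane | COc1cc(B2OC(C)(C)C(C)(C)O2)cc(OC)c1C | intermediate
9 | 3,5-dimethoxy-4-methylphenol | COc1cc(O)cc(OC)c1C | intermediate
10 | 3,5-dimethoxy-4-methylphenyl acetate | CC(=O)Oc1cc(OC)c(C)c(OC)c1 | intermediate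
11 | 1-(6-hydroxy-2,4-dimethoxy-3-methylphenyl)ethan-1-one | CC(=O)c1c(O)cc(OC)c(C)c1OC | intermediate
12 | 1-(6-hydroxy-2,4-dimethoxy-3-methylphenyl)-3-(3-{5,7-bis(benzyloxy)-2-[4-(benzyloxy)phenyl]-4-oxo-4H-chromen-8-yl}-4-methoxyphenyl)propane-1,3-dione | COc1ccc(C(=O)CC(=O)c2c(O)cc(OC)c(C)c2OC)cc1-c1c(OCc2ccccc2)cc(OCc2ccccc2)c2c(=O)cc(-c3ccc(OCc4ccccc4)cc3)oc12 | intermediate
13 | 5,7-bis(benzyloxy)-2-[4-(benzyloxy)phenyl]-8-[5-(5,7-dimethoxy-6-methyl-4-oxo-4H-chromen-2-yl)-2-methoxyphenyl]-4H-chromen-4-one | COc1ccc(-c2cc(=O)c3c(OC)c(C)c(OC)cc3o2)cc1-c1c(OCc2ccccc2)cc(OCc2ccccc2)c2c(=O)cc(-c3ccc(OCc4ccccc4)cc3)oc12 | intermediate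
14 | Taiwanhomoflavone A | COc1ccc(-c2cc(=O)c3c(O)c(C)c(OC)cc3o2)cc1-c1c(O)cc(O)c2c(=O)cc(-c3ccc(O)cc3)oc12 | target

## Step count and risks

Total step count: 7. Longest linear sequence: 4 steps (1 → 2 → 6 → 13 → 14; the branch 7 → 9 → 11 → 13 → 14 is equally long).

**Step 3** is the most likely to fail. The carbenoid may be diverted by the chromone carbonyl (carbonyl ylide), by the benzyl groups or by O–H insertion into phenol 5, and some attack at C6 is possible. The fallback sets out from 2 and replaces C–H functionalisation with halogenation and cross-coupling. Iodination with NIS and catalytic TFA in MeCN at room temperature gives 5,7-bis(benzyloxy)-2-[4-(benzyloxy)phenyl]-8-iodo-4H-chromen-4-one F1. Suzuki–Miyaura coupling of F1 with commercial [2-methoxy-5-(methoxycarbonyl)phenyl]boronic acid (COC(=O)c1ccc(OC)c(B(O)O)c1), Pd(PPh3)4 and K3PO4 in dioxane/H2O at 90 °C comes back to the route at 6.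

**Step 6** is the second risk. The para-methoxy benzoate 6 is a weak acylating agent, and the hindered dianion of 11 may react slowly or incompletely. The fallback sets out from 6 and makes the acyl transfer intramolecular. LiOH in THF/H2O at room temperature, then acidification, gives 3-{5,7-bis(benzyloxy)-2-[4-(benzyloxy)phenyl]-4-oxo-4H-chromen-8-yl}-4-methoxybenzoic acid F2. Esterification of F2 with the phenol of 11 (EDC·HCl, DMAP, CH2Cl2) gives 2-acetyl-3,5-dimethoxy-4-methylphenyl 3-{5,7-bis(benzyloxy)-2-[4-(benzyloxy)phenyl]-4-oxo-4H-chromen-8-yl}-4-methoxybenzoate F3. Baker–Venkataraman rearrangement of F3 with KOC(CH3)3 in THF comes back to the route at diketone 12, which is cyclodehydrated as in step 6.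

**Step 7** is the third risk. One BCl3 treatment may leave the 5-OMe partly intact or start to attack the 7- or 4'-OMe. The fallback sets out from 13 and separates the two deprotections. Hydrogenolysis (H2 at 1 atm, 10% Pd/C, THF/MeOH) gives 8-[5-(5,7-dimethoxy-6-methyl-4-oxo-4H-chromen-2-yl)-2-methoxyphenyl]-5,7-dihydroxy-2-(4-hydroxyphenyl)-4H-chromen-4-one F4. Chelation-selective 5-O-demethylation of F4 with AlCl3 in MeCN at 60 °C comes back to the route at 14.

## Further compounds

F1 | step 3 | 5,7-bis(benzyloxy)-2-[4-(benzyloxy)phenyl]-8-iodo-4H-chromen-4-one | O=c1cc(-c2ccc(OCc3ccccc3)cc2)oc2c(I)c(OCc3ccccc3)cc(OCc3ccccc3)c12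
F2 | step 6 | 3-{5,7-bis(benzyloxy)-2-[4-(benzyloxy)phenyl]-4-oxo-4H-chromen-8-yl}-4-methoxybenzoic acid | OC(=O)c1ccc(OC)c(-c2c(OCc3ccccc3)cc(OCc3ccccc3)c3c(=O)cc(-c4ccc(OCc5ccccc5)cc4)oc23)c1
F3 | step 6 | 2-acetyl-3,5-dimethoxy-4-methylphenyl 3-{5,7-bis(benzyloxy)-2-[4-(benzyloxy)phenyl]-4-oxo-4H-chromen-8-yl}-4-methoxybenzoate | CC(=O)c1c(OC(=O)c2ccc(OC)c(-c3c(OCc4ccccc4)cc(OCc4ccccc4)c4c(=O)cc(-c5ccc(OCc6ccccc6)cc5)oc34)c2)cc(OC)c(C)c1OC
F4 | step 7 | 8-[5-(5,7-dimethoxy-6-methyl-4-oxo-4H-chromen-2-yl)-2-methoxyphenyl]-5,7-dihydroxy-2-(4-hydroxyphenyl)-4H-chromen-4-one | COc1ccc(-c2cc(=O)c3c(OC)c(C)c(OC)cc3o2)cc1-c1c(O)cc(O)c2c(=O)cc(-c3ccc(O)cc3)oc12
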